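**Retrosynthetic overview**

1. Sophonorol D ⇒ a tetraketide pyrone carrying an (S)-2-aryl-oxirane. One base-mediated operation opens the pyrone, closes ring A by Claisen cyclisation and closes ring C by phenoxide opening of the epoxide at CH2, so the C3–O bond is never broken.
2. Tetraketide pyrone ⇒ dianion of triacetic acid lactone + methyl (S)-2-arylglycidate (Claisen C-acylation).
3. (S)-Glycidate ⇒ α-aryl acrolein; organocatalytic nucleophilic epoxidation sets the only stereocentre, then CHO → CO2Me.
4. α-Aryl acrolein ⇒ aryl bromide + 2-bromoallyl alcohol (Suzuki coupling, MnO2); aryl bromide ⇒ 2,4-dimethoxyphenol (silylation, ortho-metalation/prenylation, bromination).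
5. Ring order: ring B is bought as the arene; rings A and then C both form in the last step.

Assumption: the SMILES denotes the (3S)-enantiomer (CIP order OH > C4 > C2 > aryl); the four bought compounds are taken as catalogue chemicals.

Abbreviations: TIPS = tri(propan-2-yl)silyl; Ar = 2,4-dimethoxy-3-(3-methylbut-2-en-1-yl)-5-(TIPS-oxy)phenyl.

**Route**

Step 1
Reactants: 1 2,4-dimethoxyphenol
Product: 2 (2,4-dimethoxyphenoxy)tri(propan-2-yl)silane
Conditions: TIPSCl, imidazole, DMF, rt
Reagents that add atoms: chlorotri(propan-2-yl)silane (TIPSCl), CC(C)[Si](Cl)(C(C)C)C(C)C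
Why: Imidazole-promoted O-silylation of the phenol gives a bulky, non-directing silyl ether that survives organolithiums and shields C6.

Step 2
Reactants: 2 (2,4-dimethoxyphenoxy)tri(propan-2-yl)silane; 3 1-bromo-3-methylbut-2-ene (prenyl bromide)
Product: 5 [2,4-dimethoxy-3-(3-methylbut-2-en-1-yl)phenoxy]tri(propan-2-yl)silane, via 3-lithioarene 4 (not isolated)
Conditions: n-BuLi, TMEDA, THF, 0 °C; then CuBr·SMe2 (10 mol%), 3, −78 → 0 °C
Reagents that add atoms: none
Why: Directed ortho-metalation takes place at the carbon flanked by the two methoxy groups (as in 1,2,4-trialkoxybenzenes), and copper-catalysed SN2 allylation with prenyl bromide gives the linear prenyl arene.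

Step 3
Reactants: 5 [2,4-dimethoxy-3-(3-methylbut-2-en-1-yl)phenoxy]tri(propan-2-yl)silane
Product: 6 [5-bromo-2,4-dimethoxy-3-(3-methylbut-2-en-1-yl)phenoxy]tri(propan-2-yl)silane
Conditions: NBS (1.02 equiv), MeCN, −30 → 0 °C, dark
Reagents that add atoms: N-bromosuccinimide, O=C1CCC(=O)N1Br
Why: Electrophilic aromatic bromination goes to C5 (para to one OMe, ortho to the other, remote from OTIPS) and should be much faster on this trialkoxyarene than NBS attack on the isolated trisubstituted alkene in dry MeCN in the dark.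

Step 4
Reactants: 6 [5-bromo-2,4-dimethoxy-3-(3-methylbut-2-en-1-yl)phenoxy]tri(propan-2-yl)silane; 7 2-bromoprop-2-en-1-ol
Product: 10 2-Ar-prop-2-en-1-ol, via aryllithium 8 (not isolated), via lithium aryltrimethoxyborate 9 (not isolated)
Conditions: n-BuLi, THF, −78 °C; B(OMe)3, −78 °C → rt; then 7, Pd(OAc)2/SPhos (cat.), aq K3PO4, 45 °C
Reagents that add atoms: none
Why: Bromine–lithium exchange, borylation and in situ Suzuki–Miyaura coupling with the vinylic bromide give the 2-arylallyl alcohol without isolating the electron-rich boronate, which is prone to protodeboronation.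

Step 5
Reactants: 10 2-Ar-prop-2-en-1-ol
Product: 11 2-Ar-prop-2-enal
Conditions: MnO2, CH2Cl2, rt; filtered and used at once
Reagents that add atoms: none
Why: MnO2 oxidises only the allylic alcohol to the α-aryl acrolein and leaves the prenyl alkene and the silyl ether untouched.

Step 6
Reactants: 11 2-Ar-prop-2-enal
Product: 12 (S)-2-Ar-oxirane-2-carbaldehyde
Conditions: 2-[diphenyl(methyldiphenylsilyloxy)methyl]pyrrolidine (10 mol%, the enantiomer that delivers (S)-12), 35% aq H2O2, CH2Cl2, rt
Reagents that add atoms: hydrogen peroxide, OO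
Why: This is an iminium/enamine-catalysed asymmetric Weitz–Scheffer epoxidation of an α-substituted acrolein (diarylprolinol silyl ether catalysis), in which H2O2 adds to the CH2 terminus and the enamine (aryl anti to N) closes onto the peroxide oxygen on the face remote from the CPh2(OSi) group, so that the catalyst of the required handedness should give the (S)-configured quaternary centre while nucleophilic H2O2 ignores the electron-rich prenyl alkene.

Step 7
Reactants: 12 (S)-2-Ar-oxirane-2-carbaldehyde
Product: 14 methyl (S)-2-Ar-oxirane-2-carboxylate, via epoxy acid 13 (not isolated)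
Conditions: NaClO2, NaH2PO4, 35% aq H2O2, MeCN/H2O, 0 °C; then MeI, K2CO3, DMF, 0 °C → rt
Reagents that add atoms: sodium chlorite, [Na+].[O-]Cl=O; iodomethane, CI
Why: Pinnick oxidation of the non-enolisable aldehyde with H2O2 as hypochlorite scavenger (which protects the prenyl group) and O-methylation of the carboxylate leave the quaternary centre and its C–O bonds untouched.

Step 8
Reactants: 14 methyl (S)-2-Ar-oxirane-2-carboxylate; 15 4-hydroxy-6-methyl-2H-pyran-2-one (triacetic acid lactone)
Product: 17 4-hydroxy-6-{2-oxo-2-[(S)-2-Ar-oxiran-2-yl]ethyl}-2H-pyran-2-one, via dilithio lactone dianion 16 (not isolated)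
Conditions: 15 (3 equiv), LDA (6.2 equiv), THF/DMPU, −78 °C; then 14, −78 → −20 °C; AcOH
Reagents that add atoms: none
Why: Claisen C-acylation of the triacetic acid lactone dianion at its 6-methyl carbon (polyketide chain extension) installs the tetraketide, with excess dianion absorbing the acidic product proton and the epoxide inert to the hard dienolate at low temperature.

Step 9
Reactants: 17 4-hydroxy-6-{2-oxo-2-[(S)-2-Ar-oxiran-2-yl]ethyl}-2H-pyran-2-one
Product: 21 sophonorol D, via trioxo ester 18 (not isolated), via epoxy ketone 19 (not isolated), via silyl isoflavanone 20 (not isolated)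
Conditions: KOH (10 equiv), dry degassed MeOH, 0 → 55 °C; then AcOH to pH 6
Reagents that add atoms: none
Why: Proposed new method: methoxide opens the pyrone to the 3,5,7-trioxo ester, the doubly activated C6 carbanion attacks the ester carbonyl (Claisen cyclisation, ring A as a 2,4,6-trihydroxyaryl ketone), and an ortho-phenoxide then opens the epoxide at its unhindered CH2 (6-endo, ring C), so the C3–O bond and the (S) configuration are retained and the aryl silyl ether is methanolysed in the same pot; the closest known reactions are the base-induced rearrangement of 6-(2-oxoalkyl)-4-hydroxy-2-pyrones to acylphloroglucinols with non-chelating KOH/MeOH (Mg(OMe)2 gives the aldol mode instead) and the Algar–Flynn–Oyamada-type phenoxide opening of α-keto epoxides to 3-hydroxychromanones.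

**Compound list**

1 | 2,4-dimethoxyphenol | COc1ccc(O)c(OC)c1 | starting material
2 | (2,4-dimethoxyphenoxy)tri(propan-2-yl)silane | COc1ccc(O[Si](C(C)C)(C(C)C)C(C)C)c(OC)c1 | intermediate
3 | 1-bromo-3-methylbut-2-ene (prenyl bromide) | CC(C)=CCBr | starting material
4 | [2,6-dimethoxy-3-(TIPS-oxy)phenyl]lithium | COc1ccc(O[Si](C(C)C)(C(C)C)C(C)C)c(OC)c1[Li] | intermediate
5 | [2,4-dimethoxy-3-(3-methylbut-2-en-1-yl)phenoxy]tri(propan-2-yl)silane | COc1ccc(O[Si](C(C)C)(C(C)C)C(C)C)c(OC)c1CC=C(C)C | intermediate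
6 | [5-bromo-2,4-dimethoxy-3-(3-methylbut-2-en-1-yl)phenoxy]tri(propan-2-yl)silane (Ar–Br) | COc1c(Br)cc(O[Si](C(C)C)(C(C)C)C(C)C)c(OC)c1CC=C(C)C | intermediate
7 | 2-bromoprop-2-en-1-ol | OCC(Br)=C | starting material
8 | Ar–Li | COc1c([Li])cc(O[Si](C(C)C)(C(C)C)C(C)C)c(OC)c1CC=C(C)C | intermediate
9 | lithium Ar-trimethoxyborate | [Li+].COc1c(cc(O[Si](C(C)C)(C(C)C)C(C)C)c(OC)c1CC=C(C)C)[B-](OC)(OC)OC | intermediate
10 | 2-Ar-prop-2-en-1-ol | COc1c(C(=C)CO)cc(O[Si](C(C)C)(C(C)C)C(C)C)c(OC)c1CC=C(C)C | intermediate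
11 | 2-Ar-prop-2-enal | COc1c(C(=C)C=O)cc(O[Si](C(C)C)(C(C)C)C(C)C)c(OC)c1CC=C(C)C | intermediate
12 | (S)-2-Ar-oxirane-2-carbaldehyde | O=C[C@]1(c2cc(O[Si](C(C)C)(C(C)C)C(C)C)c(OC)c(CC=C(C)C)c2OC)CO1 | intermediate
13 | (S)-2-Ar-oxirane-2-carboxylic acid | OC(=O)[C@]1(c2cc(O[Si](C(C)C)(C(C)C)C(C)C)c(OC)c(CC=C(C)C)c2OC)CO1 | intermediate
14 | methyl (S)-2-Ar-oxirane-2-carboxylate | COC(=O)[C@]1(c2cc(O[Si](C(C)C)(C(C)C)C(C)C)c(OC)c(CC=C(C)C)c2OC)CO1 | intermediate
15 | 4-hydroxy-6-methyl-2H-pyran-2-one (triacetic acid lactone) | Cc1cc(O)cc(=O)o1 | starting material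
16 | dilithium salt of the dianion of 15 (4-oxido, 6-CH2 carbanion) | [Li+].[Li+].[CH2-]c1cc([O-])cc(=O)o1 | intermediate
17 | 4-hydroxy-6-{2-oxo-2-[(S)-2-Ar-oxiran-2-yl]ethyl}-2H-pyran-2-one | O=c1cc(O)cc(CC(=O)[C@]2(c3cc(O[Si](C(C)C)(C(C)C)C(C)C)c(OC)c(CC=C(C)C)c3OC)CO2)o1 | intermediate
18 | methyl 7-[(S)-2-Ar-oxiran-2-yl]-3,5,7-trioxoheptanoate | COC(=O)CC(=O)CC(=O)CC(=O)[C@]1(c2cc(O[Si](C(C)C)(C(C)C)C(C)C)c(OC)c(CC=C(C)C)c2OC)CO1 | intermediate
19 | [(S)-2-Ar-oxiran-2-yl](2,4,6-trihydroxyphenyl)methanone | O=C(c1c(O)cc(O)cc1O)[C@]1(c2cc(O[Si](C(C)C)(C(C)C)C(C)C)c(OC)c(CC=C(C)C)c2OC)CO1 | intermediate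
20 | (3S)-3-Ar-3,5,7-trihydroxy-2,3-dihydro-4H-chromen-4-one (5'-O-TIPS sophonorol D) | COc1c(O[Si](C(C)C)(C(C)C)C(C)C)cc([C@]2(O)COc3cc(O)cc(O)c3C2=O)c(OC)c1CC=C(C)C | intermediate
21 | sophonorol D, (3S)-3,5,7-trihydroxy-3-[5-hydroxy-2,4-dimethoxy-3-(3-methylbut-2-en-1-yl)phenyl]-2,3-dihydro-4H-chromen-4-one | COc1c(O)cc([C@]2(O)COc3cc(O)cc(O)c3C2=O)c(OC)c1CC=C(C)C | target

**Step count and risks**

Total: 9 steps. Longest linear sequence: 9 steps (1 → 21); lactone 15 enters in step 8 as a bought compound.

The step most likely to fail is step 9. The epoxide may be opened by methoxide before the pyrone opens, or the chain may close in the aldol sense to a resorcylate. The fallback sets out from 14 and comes back at 20, and forms the two rings one after the other from an open-chain tetraketide. Ester 14 acylates the trilithium trianion of bought methyl 3,5-dioxohexanoate F1 (LDA, THF, −78 °C), which gives trioxo ester 18 directly with no pyrone to open. Compound 18 is treated at once with K2CO3 in MeOH at 0 °C, where the C5 enolate oxygen opens the epoxide at CH2 to give the monocyclic methyl 4-[(3S)-3-Ar-3-hydroxy-4-oxo-3,4-dihydro-2H-pyran-6-yl]-3-oxobutanoate F2, which is isolated. Its C7 carbonyl is now a vinylogous ester, so the aldol path is shut. NaOMe in MeOH at 50 °C then closes ring A by vinylogous Claisen condensation to 20, which loses its silyl group in the same pot to give 21.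

The second is step 6. α-Aryl acroleins are an untested substrate class for this epoxidation, and the enal is prone to polymerise. The fallback sets out from 10 and comes back at 12, and moves the asymmetric step to the alcohol oxidation level. Sharpless asymmetric epoxidation of 10 (Ti(OiPr)4, D-(−)-diisopropyl tartrate, TBHP, 4 Å sieves, CH2Cl2, −25 °C) is directed by the allylic OH, leaves the prenyl alkene alone, and gives (R)-(2-Ar-oxiran-2-yl)methanol F3. This electron-rich benzylic epoxy alcohol is acid-labile, so it is oxidised without delay under basic Parikh–Doering conditions (SO3·pyridine, DMSO, iPr2NEt) to 12.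

The third is step 8. The ester carbonyl of 14 sits next to a quaternary carbon and may be acylated too slowly by dianion 16. The fallback sets out from 12 and comes back at 17, and replaces the Claisen acylation by aldol addition and oxidation. Dianion 16 adds to the more reactive aldehyde 12 (THF, −78 °C) to give 4-hydroxy-6-{2-hydroxy-2-[(S)-2-Ar-oxiran-2-yl]ethyl}-2H-pyran-2-one F4 as two carbinol epimers, which does not matter. F4 is kept as its triethylammonium salt, because the free hydroxypyrone would open the epoxide, and is oxidised at once (SO3·pyridine, DMSO, Et3N) to 17.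

**Further compounds**

F1 | step 9 | trilithium salt of the trianion of methyl 3,5-dioxohexanoate | [Li+].[Li+].[Li+].[CH2-]C(=O)[CH-]C(=O)[CH-]C(=O)OC
F2 | step 9 | methyl 4-[(3S)-3-Ar-3-hydroxy-4-oxo-3,4-dihydro-2H-pyran-6-yl]-3-oxobutanoate | COC(=O)CC(=O)CC1=CC(=O)[C@](O)(c2cc(O[Si](C(C)C)(C(C)C)C(C)C)c(OC)c(CC=C(C)C)c2OC)CO1
F3 | step 6 | (R)-(2-Ar-oxiran-2-yl)methanol | OC[C@]1(c2cc(O[Si](C(C)C)(C(C)C)C(C)C)c(OC)c(CC=C(C)C)c2OC)CO1
F4 | step 8 | 4-hydroxy-6-{2-hydroxy-2-[(S)-2-Ar-oxiran-2-yl]ethyl}-2H-pyran-2-one | O=c1cc(O)cc(CC(O)[C@]2(c3cc(O[Si](C(C)C)(C(C)C)C(C)C)c(OC)c(CC=C(C)C)c3OC)CO2)o1
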